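**Retrosynthetic overview**
1. C3–Br ← Appel inversion of a cis-1,3-diol; the C1 methyl carbinol ← hydride opening of a C1 spiro-epoxide ← hydroxyl-directed epoxidation of a C1 methylidene ← C1 ketone.
2. (E)-C9=CHBr ← bromomethylene Wittig reaction on the ring B enone carbonyl.
3. Ring B (formed second) ← intramolecular aldol condensation of a C6 formyl / 3-oxobutyl ketone (spiro-annulation).
4. Key C–C bond C6–C11 (the quaternary spiro carbon) ← intermolecular Michael addition of a ring A β-keto aldehyde to but-3-en-2-one, steered by the C3 silyloxy stereocentre.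
5. Ring A (present from the start) ← 5,5-dimethylcyclohex-2-en-1-one; C7 by Claisen formylation, C3–O by catalytic enantioselective conjugate borylation/oxidation.

Assumption: comments use the target locants (C1 carbinol, C3 CHBr, C5 CMe2, C6 spiro, C7=C8, C9 bromomethylidene); the ligand enantiomer named in step 3 is taken to give the (S)-carbinol (otherwise its mirror image is used); the starting enone is a catalogue compound (otherwise two steps from dimedone).

**Step 1**
Reactants: 1 5,5-dimethylcyclohex-2-en-1-one; 2 2,2,2-trifluoroethyl formate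
Product: 4 (6Z)-6-(hydroxymethylidene)-5,5-dimethylcyclohex-2-en-1-one, via lithium dienolate 3 (not isolated)
Conditions: LiN(iPr)2, THF, −78 °C; then 2, −78 °C; aq. HCl
Reagents that add atoms: none
Why: Kinetic α′-deprotonation (C6 is the only α-CH2 of the enone) and crossed Claisen condensation with the activated formate install C7, the product resting as its chelated enol; no stereocentre.

**Step 2**
Reactants: 4 (6Z)-6-(hydroxymethylidene)-5,5-dimethylcyclohex-2-en-1-one
Product: 5 (6Z)-5,5-dimethyl-6-[(propan-2-yloxy)methylidene]cyclohex-2-en-1-one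
Conditions: 2-iodopropane, K2CO3, acetone, reflux
Reagents that add atoms: 2-iodopropane, CC(C)I
Why: Williamson-type O-alkylation masks the acidic β-keto aldehyde as a vinylogous ester, so that the enone can undergo copper-catalysed conjugate addition.

**Step 3**
Reactants: 5 (6Z)-5,5-dimethyl-6-[(propan-2-yloxy)methylidene]cyclohex-2-en-1-one
Product: 7 (2Z,5S)-5-hydroxy-3,3-dimethyl-2-[(propan-2-yloxy)methylidene]cyclohexan-1-one, via pinacol boronate 6 (not isolated)
Conditions: B2pin2, CuCl (5 mol%), (R)-1-[(SP)-2-(diphenylphosphino)ferrocenyl]ethyldicyclohexylphosphine (C36H44FeP2, 6 mol%), NaOtBu (10 mol%), iPrOH, THF, rt; then NaBO3·4H2O, THF–H2O, rt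
Reagents that add atoms: bis(pinacolato)diboron, B1(OC(C)(C)C(C)(C)O1)B2OC(C)(C)C(C)(C)O2 (boron of 6); sodium perborate, [Na+].[O-]OB=O (hydroxyl oxygen of 7)
Why: Copper-catalysed enantioselective conjugate borylation at the unsubstituted enone β-carbon (the alkoxy-bearing exocyclic β-carbon is deactivated), then stereoretentive perborate oxidation of the C–B bond; the chiral bisphosphine–copper boryl complex sets the C3 carbinol centre as S.

**Step 4**
Reactants: 7 (2Z,5S)-5-hydroxy-3,3-dimethyl-2-[(propan-2-yloxy)methylidene]cyclohexan-1-one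
Product: 8 (2Z,5S)-5-[(tert-butyldiphenylsilyl)oxy]-3,3-dimethyl-2-[(propan-2-yloxy)methylidene]cyclohexan-1-one
Conditions: tBuPh2SiCl, imidazole, DMF, rt
Reagents that add atoms: tert-butyl(chloro)diphenylsilane, CC(C)(C)[Si](Cl)(c1ccccc1)c1ccccc1
Why: Standard silylation gives an acid-, amine- and ylide-stable ether whose bulk locks ring A in the chair with the C3 substituent equatorial.

**Step 5**
Reactants: 8 (2Z,5S)-5-[(tert-butyldiphenylsilyl)oxy]-3,3-dimethyl-2-[(propan-2-yloxy)methylidene]cyclohexan-1-one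
Product: 9 (2Z,5S)-5-[(tert-butyldiphenylsilyl)oxy]-2-(hydroxymethylidene)-3,3-dimethylcyclohexan-1-one
Conditions: 1 M aq. HCl, THF, rt
Reagents that add atoms: water, O
Why: Acid hydrolysis of the vinylogous ester releases the β-keto aldehyde as its chelated enol without enolising toward C2, so the β-silyloxy group is not eliminated.

**Step 6**
Reactants: 9 (2Z,5S)-5-[(tert-butyldiphenylsilyl)oxy]-2-(hydroxymethylidene)-3,3-dimethylcyclohexan-1-one; 10 but-3-en-2-one
Product: 11 (1R,4S)-4-[(tert-butyldiphenylsilyl)oxy]-2,2-dimethyl-6-oxo-1-(3-oxobutyl)cyclohexane-1-carbaldehyde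
Conditions: 10 (3 equiv), Et3N (0.2 equiv), CH2Cl2, 0 °C → rt
Reagents that add atoms: none
Why: Amine-catalysed Michael addition of the β-keto aldehyde enolate joins the two fragments at C6; in the chair with the silyloxy group equatorial the axial C5 methyl blocks one face, so the C6–C11 bond forms axially, anti to that methyl and cis to the silyloxy group, fixing the quaternary centre as R.

**Step 7**
Reactants: 11 (1R,4S)-4-[(tert-butyldiphenylsilyl)oxy]-2,2-dimethyl-6-oxo-1-(3-oxobutyl)cyclohexane-1-carbaldehyde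
Product: 13 (3S,6S)-3-[(tert-butyldiphenylsilyl)oxy]-5,5-dimethylspiro[5.5]undec-7-ene-1,9-dione, via aldol adduct 12 (not isolated)
Conditions: pyrrolidine (0.3 equiv), AcOH (0.3 equiv), toluene, 60 °C
Reagents that add atoms: none
Why: Intramolecular aldol condensation of the methyl ketone onto the non-enolisable aldehyde (more electrophilic than the hindered ring ketone; hydroxide-free conditions avoid retro-Claisen deformylation) closes ring B as a 4,4-disubstituted cyclohexenone, leaving the quaternary centre untouched (its descriptor becomes S by priority change only).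

**Step 8**
Reactants: 13 (3S,6S)-3-[(tert-butyldiphenylsilyl)oxy]-5,5-dimethylspiro[5.5]undec-7-ene-1,9-dione; 14 (bromomethyl)triphenylphosphonium bromide
Product: 15 (3S,6S,9E)-9-(bromomethylidene)-3-[(tert-butyldiphenylsilyl)oxy]-5,5-dimethylspiro[5.5]undec-7-en-1-one
Conditions: 14, NaN(SiMe3)2, THF, −78 °C; then 13, −78 °C → rt; chromatography (E isomer)
Reagents that add atoms: none
Why: The Wittig reaction with the bromomethylene ylide occurs only at the unhindered enone carbonyl (the C1 ketone is neopentyl); the C9=CHBr geometry is not intrinsically controlled, so an E/Z mixture is expected and the E isomer (Br on the C10H2 side) is isolated by chromatography.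

**Step 9**
Reactants: 15 (3S,6S,9E)-9-(bromomethylidene)-3-[(tert-butyldiphenylsilyl)oxy]-5,5-dimethylspiro[5.5]undec-7-en-1-one; 16 dimethyltitanocene Cp2TiMe2
Product: 17 tert-butyl{[(3S,6S,9E)-9-(bromomethylidene)-5,5-dimethyl-1-methylidenespiro[5.5]undec-7-en-3-yl]oxy}diphenylsilane
Conditions: 16 (3 equiv), toluene, 75 °C, dark
Reagents that add atoms: none
Why: Petasis methylenation through Cp2Ti=CH2 is non-basic and is the method of choice for a hindered, enolisable β-silyloxy ketone in the presence of an alkenyl bromide; no stereocentre.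

**Step 10**
Reactants: 17 tert-butyl{[(3S,6S,9E)-9-(bromomethylidene)-5,5-dimethyl-1-methylidenespiro[5.5]undec-7-en-3-yl]oxy}diphenylsilane
Product: 18 (3S,6S,9E)-9-(bromomethylidene)-5,5-dimethyl-1-methylidenespiro[5.5]undec-7-en-3-ol
Conditions: Bu4NF, THF, rt
Reagents that add atoms: none
Why: Fluoride cleavage of the silyl ether frees the homoallylic C3 alcohol that directs the next step.

**Step 11**
Reactants: 18 (3S,6S,9E)-9-(bromomethylidene)-5,5-dimethyl-1-methylidenespiro[5.5]undec-7-en-3-ol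
Product: 19 (1S,3S,6S,9E)-9-(bromomethylidene)-5,5-dimethylspiro[5.5]undec-7-ene-1-spiro-2'-oxiran-3-ol (C1 spiro-epoxide, oxirane oxygen cis to the 3-hydroxyl)
Conditions: tBuOOH, VO(acac)2 (5 mol%), CH2Cl2, 0 °C → rt
Reagents that add atoms: tert-butyl hydroperoxide, CC(C)(C)OO
Why: Vanadium-catalysed hydroxyl-directed epoxidation delivers oxygen to the exocyclic alkene on the face of the C3 hydroxyl (also the face anti to the axial C5 methyl), setting C1 as S, while the bromodiene, which has no directing hydroxyl, is left alone.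

**Step 12**
Reactants: 19 (1S,3S,6S,9E)-9-(bromomethylidene)-5,5-dimethylspiro[5.5]undec-7-ene-1-spiro-2'-oxiran-3-ol
Product: 20 (1S,3S,6S,9E)-9-(bromomethylidene)-1,5,5-trimethylspiro[5.5]undec-7-ene-1,3-diol
Conditions: LiBHEt3, THF, 0 °C → rt; then H2O
Reagents that add atoms: none
Why: SN2 hydride opening of the epoxide at its unsubstituted CH2 gives the C1 methyl carbinol with the C1–O bond and configuration intact; LiBHEt3 does not reduce alkenyl bromides.

**Step 13**
Reactants: 20 (1S,3S,6S,9E)-9-(bromomethylidene)-1,5,5-trimethylspiro[5.5]undec-7-ene-1,3-diol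
Product: 21 (1S,3R,6S,9E)-3-bromo-9-(bromomethylidene)-1,5,5-trimethylspiro[5.5]undec-7-en-1-ol
Conditions: CBr4, PPh3, CH2Cl2, 0 °C → rt
Reagents that add atoms: tetrabromomethane, BrC(Br)(Br)Br
Why: Appel reaction: the secondary C3 alcohol is activated as its alkoxyphosphonium ion and displaced by bromide in an SN2 step with inversion (3S to 3R), giving the equatorial bromide trans to the hindered tertiary alcohol, which does not react.

**Compound list**
1 | 5,5-dimethylcyclohex-2-en-1-one | CC1(C)CC=CC(=O)C1 | starting material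
2 | 2,2,2-trifluoroethyl formate | O=COCC(F)(F)F | starting material
3 | lithium 3,3-dimethylcyclohexa-1,5-dien-1-olate | [Li+].[O-]C1=CC(C)(C)CC=C1 | intermediate (not isolated)
4 | (6Z)-6-(hydroxymethylidene)-5,5-dimethylcyclohex-2-en-1-one | CC1(C)CC=CC(=O)/C1=C\O | intermediate
5 | (6Z)-5,5-dimethyl-6-[(propan-2-yloxy)methylidene]cyclohex-2-en-1-one | CC1(C)CC=CC(=O)/C1=C\OC(C)C | intermediate
6 | (2Z,5S)-3,3-dimethyl-2-[(propan-2-yloxy)methylidene]-5-(4,4,5,5-tetramethyl-1,3,2-dioxaborolan-2-yl)cyclohexan-1-one | CC1(C)C[C@H](B2OC(C)(C)C(C)(C)O2)CC(=O)/C1=C\OC(C)C | intermediate (not isolated)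
7 | (2Z,5S)-5-hydroxy-3,3-dimethyl-2-[(propan-2-yloxy)methylidene]cyclohexan-1-one | CC1(C)C[C@H](O)CC(=O)/C1=C\OC(C)C | intermediate
8 | (2Z,5S)-5-[(tert-butyldiphenylsilyl)oxy]-3,3-dimethyl-2-[(propan-2-yloxy)methylidene]cyclohexan-1-one | CC1(C)C[C@H](O[Si](c2ccccc2)(c2ccccc2)C(C)(C)C)CC(=O)/C1=C\OC(C)C | intermediate
9 | (2Z,5S)-5-[(tert-butyldiphenylsilyl)oxy]-2-(hydroxymethylidene)-3,3-dimethylcyclohexan-1-one | CC1(C)C[C@H](O[Si](c2ccccc2)(c2ccccc2)C(C)(C)C)CC(=O)/C1=C\O | intermediate
10 | but-3-en-2-one | CC(=O)C=C | starting material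
11 | (1R,4S)-4-[(tert-butyldiphenylsilyl)oxy]-2,2-dimethyl-6-oxo-1-(3-oxobutyl)cyclohexane-1-carbaldehyde | CC1(C)C[C@H](O[Si](c2ccccc2)(c2ccccc2)C(C)(C)C)CC(=O)[C@]1(C=O)CCC(C)=O | intermediate
12 | (3S,6R)-3-[(tert-butyldiphenylsilyl)oxy]-7-hydroxy-5,5-dimethylspiro[5.5]undecane-1,9-dione (C7 epimers) | CC1(C)C[C@H](O[Si](c3ccccc3)(c3ccccc3)C(C)(C)C)CC(=O)[C@@]12C(O)CC(=O)CC2 | intermediate (not isolated)
13 | (3S,6S)-3-[(tert-butyldiphenylsilyl)oxy]-5,5-dimethylspiro[5.5]undec-7-ene-1,9-dione | CC1(C)C[C@H](O[Si](c3ccccc3)(c3ccccc3)C(C)(C)C)CC(=O)[C@@]12C=CC(=O)CC2 | intermediate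
14 | (bromomethyl)triphenylphosphonium bromide | [Br-].BrC[P+](c1ccccc1)(c1ccccc1)c1ccccc1 | starting material
15 | (3S,6S,9E)-9-(bromomethylidene)-3-[(tert-butyldiphenylsilyl)oxy]-5,5-dimethylspiro[5.5]undec-7-en-1-one | CC1(C)C[C@H](O[Si](c3ccccc3)(c3ccccc3)C(C)(C)C)CC(=O)[C@@]12C=C/C(=C/Br)CC2 | intermediate
16 | dimethyltitanocene Cp2TiMe2 | C[Ti](C)(C1C=CC=C1)C1C=CC=C1 | starting material
17 | tert-butyl{[(3S,6S,9E)-9-(bromomethylidene)-5,5-dimethyl-1-methylidenespiro[5.5]undec-7-en-3-yl]oxy}diphenylsilane | CC1(C)C[C@H](O[Si](c3ccccc3)(c3ccccc3)C(C)(C)C)CC(=C)[C@@]12C=C/C(=C/Br)CC2 | intermediate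
18 | (3S,6S,9E)-9-(bromomethylidene)-5,5-dimethyl-1-methylidenespiro[5.5]undec-7-en-3-ol | CC1(C)C[C@H](O)CC(=C)[C@@]12C=C/C(=C/Br)CC2 | intermediate
19 | (1S,3S,6S,9E)-9-(bromomethylidene)-5,5-dimethylspiro[5.5]undec-7-ene-1-spiro-2'-oxiran-3-ol | CC1(C)C[C@H](O)C[C@@]3(CO3)[C@@]12C=C/C(=C/Br)CC2 | intermediate
20 | (1S,3S,6S,9E)-9-(bromomethylidene)-1,5,5-trimethylspiro[5.5]undec-7-ene-1,3-diol | CC1(C)C[C@H](O)C[C@](C)(O)[C@@]12C=C/C(=C/Br)CC2 | intermediate
21 | (1S,3R,6S,9E)-3-bromo-9-(bromomethylidene)-1,5,5-trimethylspiro[5.5]undec-7-en-1-ol | CC1(C)C[C@@H](Br)C[C@](C)(O)[C@@]12C=C/C(=C/Br)CC2 | target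

**Totals**
Total step count: 13. Longest linear sequence: 13 steps (1 → 21).

**Three steps most likely to fail**

Step 8 (bromomethylenation). The E/Z ratio at C9=CHBr is not controlled and the ylide is basic toward the β-silyloxy ketone. The fallback sets out from 13. A boron-Wittig olefination with LiCH(Bpin)2 (from CH2(Bpin)2 and lithium 2,2,6,6-tetramethylpiperidide, THF, −78 °C → rt) gives the (9E)-alkenyl pinacol boronate F1. Its isomers are robust on silica and are separated there. Stereoretentive bromodeboronation with CuBr2 (MeOH–H2O, 70 °C) then returns to the route at 15.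

Step 9 (methylenation of the neopentyl C1 ketone). The ketone is flanked by the spiro centre and may resist the titanium reagent. The fallback sets out from 15. Me3SiCH2Li/CeCl3 (THF, −78 °C), a non-basic organocerium that adds to very hindered enolisable ketones, gives the β-hydroxysilane F2. Peterson elimination with KH (THF, 0 °C → rt) returns to the route at 17.

Step 11 (homoallylic hydroxyl-directed epoxidation). The equatorial C3 hydroxyl may deliver poorly to the exocyclic alkene. The fallback sets out from 15 and replaces the homoallylic by an allylic direction: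
- MeLi/CeCl3 (THF, −78 °C) adds to the C1 ketone to give the tertiary alcohol F3 (either C1 epimer serves).
- Dehydration with methyl N-(triethylammoniosulfonyl)carbamate (benzene, 50 °C) gives the endocyclic C1=C2 alkene F4. Any exocyclic isomer formed alongside is 17 itself and rejoins the main line.
- Bu4NF gives the allylic alcohol F5.
- VO(acac)2/tBuOOH epoxidises it syn to the hydroxyl to give the cis-epoxy alcohol F6.
- LiBHEt3 opens the epoxide at the secondary C2 (C1 is fully substituted) and returns to the route at 20.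

**Further compounds**
F1 | step 8 | (3S,6S,9E)-3-[(tert-butyldiphenylsilyl)oxy]-5,5-dimethyl-9-[(4,4,5,5-tetramethyl-1,3,2-dioxaborolan-2-yl)methylidene]spiro[5.5]undec-7-en-1-one | CC1(C)C[C@H](O[Si](c3ccccc3)(c3ccccc3)C(C)(C)C)CC(=O)[C@@]12C=C/C(=C/B3OC(C)(C)C(C)(C)O3)CC2
F2 | step 9 | (3S,6S,9E)-9-(bromomethylidene)-3-[(tert-butyldiphenylsilyl)oxy]-5,5-dimethyl-1-[(trimethylsilyl)methyl]spiro[5.5]undec-7-en-1-ol (C1 epimers) | CC1(C)C[C@H](O[Si](c3ccccc3)(c3ccccc3)C(C)(C)C)CC(O)(C[Si](C)(C)C)[C@@]12C=C/C(=C/Br)CC2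
F3 | step 11 | (3S,6S,9E)-9-(bromomethylidene)-3-[(tert-butyldiphenylsilyl)oxy]-1,5,5-trimethylspiro[5.5]undec-7-en-1-ol (C1 epimers) | CC1(C)C[C@H](O[Si](c3ccccc3)(c3ccccc3)C(C)(C)C)CC(C)(O)[C@@]12C=C/C(=C/Br)CC2
F4 | step 11 | tert-butyl{[(3S,6S,9E)-9-(bromomethylidene)-1,5,5-trimethylspiro[5.5]undeca-1,7-dien-3-yl]oxy}diphenylsilane | CC1(C)C[C@H](O[Si](c3ccccc3)(c3ccccc3)C(C)(C)C)C=C(C)[C@@]12C=C/C(=C/Br)CC2
F5 | step 11 | (3S,6S,9E)-9-(bromomethylidene)-1,5,5-trimethylspiro[5.5]undeca-1,7-dien-3-ol | CC1(C)C[C@H](O)C=C(C)[C@@]12C=C/C(=C/Br)CC2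
F6 | step 11 | (1R,2S,3S,6S,9E)-9-(bromomethylidene)-1,2-epoxy-1,5,5-trimethylspiro[5.5]undec-7-en-3-ol | CC1(C)C[C@H](O)[C@@H]3O[C@]3(C)[C@@]12C=C/C(=C/Br)CC2
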